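## Analysis of the target

Target 36 is a benzotropolone. A benzene ring (C1–C4, C4a, C9a) is fused to a seven-membered ring (C4a, C5–C9, C9a) that carries the hydroxy-ketone pair on C5/C6, with further phenols on C3 and C4. Two 5,7-dihydroxyflavan-3-ol units are attached through their C2 atoms: flavan A on C8 of the seven-membered ring, flavan B on C1 of the benzene ring. Only flavan A is esterified on O3, as the 3,4,5-trihydroxybenzoate. There are four stereocentres in two remote pairs, each 2,3-cis and (2R,3R); the pairs cannot relay to each other, but both can come from one chiral building block. The molecule is an oxidation-prone polyphenol: the tropolone chelates metals and can be over-reduced, the cis-flavans epimerise at C2 with base and ionise with acid, and the aryl ester is base-labile, so the last steps must be neutral. The hard parts are the fully unsymmetrical benzotropolone, telling the two flavans apart for a single acylation, and the less stable cis arrangement twice. The strategy rests on the seven-membered ring. C6 (carbonyl carbon) and C7 (CH) lie between C5, the C–OH carbon bonded to C4a, and C8, the carbon bearing flavan A. Without C6 and C7, C5 is bonded to C8 and the ring is that of a 1-indanone with C5 as its carbonyl carbon and C8 as its C2. C2 of flavan A, at the ketone level, is then a 2-acyl group, so an alkene inserted into the C1–C2 bond of a 2-acyl-1-indanone gives the ring.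

## Retrosynthetic reasoning

**36 to 35.** The eleven phenolic and alcoholic O–benzyl bonds of 35 are cut last. Hydrogenolysis is the only global unmasking that is neutral, which the ester, the tropolone and the cis-flavans all require.

**35 to 33 and 34.** The ester C–O bond at O3 of flavan A is cut to alcohol 33 and acid 34. The ester would not survive enolates, hydride or fluoride, so it comes late. In 33 the O3 of flavan A is free while that of flavan B is a benzyl ether; this difference is set at the start by protecting the two chains differently (silyl in 15, benzyl in 16).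

**33 to 32 to 30.** In each flavan the O1–C2 and C2–H bonds are cut, which opens both pyran rings to diketone 30 with two masked phenols. This puts carbonyl groups on the two carbons attached to the benzotropolone, which are the acyl groups that the rest of the plan can install. Forward, one reductive etherification must close both rings and set both C2 centres cis to the C3 oxygen already present.

**30 to 29 and 18.** The bond between C1 of the benzene ring and the chain B carbonyl is cut to boronic acid 29 and thioester 18. A base-free acyl cross-coupling is chosen because both chains carry an enolisable α-oxygenated stereocentre and the tropone and ketone carbonyls exclude aryl-lithium or -magnesium chemistry. 29 comes from bromide 27; the bromine has been in place since step 1.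

**27 to 26 to 24 to 23.** These are oxidation-level and protecting-group changes only. The tropolone ether 27 comes from tropolone 26, and 26 from acetoxy ketone 23 by acetate removal (24), oxidation to the 1,2-dione (25) and loss of two hydrogens.

**23 to 20 and 21 (key disconnection).** The C5–C6 and C7–C8 bonds are cut, which takes C6 and C7 out as alkene 21 and leaves the 2-acyl-1-indanone 20. Cutting here gains most: the seven-membered ring and the C6 oxygen come from a five-membered ring that is easy to make. The whole C2–C3–C4 chain of flavan A, with C3 configured, rides through as the acyl group. Forward, the ring enol of 20 must add 21 so that the acetoxy carbon bonds to the enol carbon, and the cyclobutanol must fragment.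

**20 to 8 and 15.** The bond between C2 of the indanone and the acyl carbon is cut to indanone 8 and ester 15, a crossed Claisen acylation.

**8 to 6 to 2 and 3 to 1.** The aryl–carbonyl bond of 8 is cut to acid 6. The bromine of 6 blocks the position para to an ether oxygen, so closure must occur next to the benzyloxy group, which gives the 7-oxygenated indanone. 6 comes from aldehyde 2 and 3 by a two-carbon homologation, and 2 from 1 by bromination.

**15 and 18 to 14 to 10 and 11 to 9.** Both chains come from hydroxy ester 14. Its aryl–CH2 bond is cut to the metalated form of 10 and epoxide 11, which supplies the stereocentre unchanged. The methoxymethyl ether of 10 directs the metalation and masks the oxygen that becomes O1 of each flavan.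

## Alternatives that were turned down

**Alternative 1:** The O1–C2 bond of flavan A is cut at the flavanone level, giving the 2'-hydroxychalcone A1, whose enone β-carbon carries the finished, benzylated benzotropolone with flavan B attached. In the forward step a bifunctional amine–thiourea organocatalyst of the cinchona family closes A1 by conjugate addition of the phenol and gives flavanone A2 with C2 set.
- For: C2 is set by the catalyst and does not depend on a neighbouring centre, the conditions are mild, and A1 comes from a simple condensation. On this point it is stronger than the chosen route, where C2 depends on substrate-controlled hydride delivery.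
- Against: A2 has no oxygen on C3 and a carbonyl on C4. Reaching the 2,3-cis flavan-3-ol needs α-hydroxylation (which gives the trans relationship), removal of the C4 carbonyl and inversion at C3. The C2 centre of a flavanone opens by retro-addition under the basic conditions these steps need. The enone of A1 is cross-conjugated with an electrophilic tropone ether.
- Comparison: the alternative says nothing about how the seven-membered ring is made. The chosen strategy makes that ring, brings C3 in already oxygenated and configured, and needs no redox work at C3 or C4.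

**Alternative 2:** The C3–C4 and O1–C2 bonds of flavan A are cut, giving the 8-hydroxyacetyl benzotropolone A3 and an ortho-quinone methide released by base from sulfone A4. A dinuclear zinc alkoxide catalyst, built from a dialkylzinc and a chiral bis(prolinol)phenol ligand, adds the enolate of A3 to the quinone methide; the phenoxide closes on the ketone to give hemiketal A5 with C3 set.
- For: two bonds and ring C form in one step, the C3 hydroxyl is free for acylation without a silyl group, and A5 is then reduced just as in the endgame chosen here. It is stronger on step count within flavan A.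
- Against: the donor is a hydroxy ketone on a chelating tropone ether that competes for zinc, so the catalyst must create a centre that the chosen route buys. A3 must already contain the seven-membered ring, flavan B and a hydroxyacetyl group on C8, all made by other means.
- Comparison: the chosen strategy offers the ring construction itself and a C3 centre of certain configuration.

**Alternative 3:** The C5–C6 and C6–C7 bonds are cut so that only C6 is inserted, into the silyl enol ether A6 of a tetralone ester. A dibromo-substituted carbene, made from the haloform and base, adds to the enol ether; the siloxy dibromocyclopropane opens with loss of bromide to bromo enone A7.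
- For: it is thermal and scalable with no orientation question, C6 arrives with a heteroatom (bromine) and one ring double bond is already present. It is stronger than the chosen route in oxidation-state economy and in needing no photochemistry.
- Against: one carbon only, so a six-membered precursor is needed, which is longer to make than indanone 8. C8 carries an ester, the wrong polarity for attaching the flavan A chain; that chain and both its stereocentres would have to be built afterwards. The bromotropone must still be hydrolysed under forcing base.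
- Comparison: the chosen strategy inserts both carbons at once and carries the complete, configured chain through the ring expansion.

Key step: step 11

Assumption (remark on the chemistry): the two hydroxy-ketone tautomers of the benzotropolone interconvert freely. 26 and its ethers are drawn as 5-oxo forms and 36 as the 6-oxo form; the benzyl ether of 27 is drawn on O6, and the O5 isomer would converge in step 20.

Abbreviations in names: Bn = benzyl, MOM = methoxymethyl, TBS = tert-butyldimethylsilyl, Ar = 2,4-bis(benzyloxy)-6-(methoxymethoxy)phenyl.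

## Route

Step 1
Reactants: 1 3,4-bis(benzyloxy)benzaldehyde
Product: 2 2-bromo-4,5-bis(benzyloxy)benzaldehyde
Conditions: Br2, NaOAc, AcOH, rt
Reagents that add atoms: bromine, BrBr
Why: Electrophilic aromatic bromination; the free position para to the 3-benzyloxy group and ortho to the formyl group is the most activated, as in other 3,4-dialkoxybenzaldehydes. The bromine later blocks this position in the ring closure and is the coupling handle for chain B.

Step 2
Reactants: 2 2-bromo-4,5-bis(benzyloxy)benzaldehyde; 3 Meldrum's acid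
Product: 6 3-[2-bromo-4,5-bis(benzyloxy)phenyl]propanoic acid, via benzylidene Meldrum's acid 4 (not isolated), via benzyl Meldrum's acid 5 (not isolated)
Conditions: HCO2H/Et3N, 95 °C
Reagents that add atoms: none
Why: Knoevenagel condensation, conjugate reduction of the alkylidene by formate and decarboxylative hydrolysis run in one pot. No metal–hydrogen conditions are used, so the aryl bromide and benzyl ethers are safe.

Step 3
Reactants: 6 3-[2-bromo-4,5-bis(benzyloxy)phenyl]propanoic acid
Product: 8 4-bromo-6,7-bis(benzyloxy)indan-1-one, via acid chloride 7 (not isolated)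
Conditions: (COCl)2, cat. DMF, CH2Cl2, 0 °C to rt; then SnCl4, CH2Cl2, −78 to −20 °C
Reagents that add atoms: none
Why: Intramolecular Friedel–Crafts acylation; the only free ortho position is the one next to a benzyloxy group, so closure there gives the 7-oxygenated indanone. The mild Lewis acid at low temperature should spare the benzyl ethers.

Step 4
Reactants: 9 3,5-bis(benzyloxy)phenol
Product: 10 1,3-bis(benzyloxy)-5-(methoxymethoxy)benzene
Conditions: MOMCl, i-Pr2NEt, CH2Cl2, 0 °C to rt
Reagents that add atoms: chloromethyl methyl ether, COCCl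
Why: O-alkylation of the phenol. The MOM group directs the next metalation and is the acid-labile mask of the oxygen that becomes O1 of each flavan.

Step 5
Reactants: 10 1,3-bis(benzyloxy)-5-(methoxymethoxy)benzene; 11 methyl (R)-glycidate
Product: 14 methyl (2R)-3-Ar-2-hydroxypropanoate, via aryllithium 12 (not isolated), via arylmagnesium bromide 13 (not isolated)
Conditions: n-BuLi, TMEDA, THF, −40 to 0 °C; MgBr2·OEt2, −40 °C; CuI (cat.), 11, −40 to −20 °C
Reagents that add atoms: none
Why: Directed ortho-metalation next to the MOM ether (the two such positions are equivalent), transmetalation, then copper-catalysed opening of the epoxide at its CH2 terminus. The stereocentre of 11 is not touched, so its (R) configuration carries over.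

Step 6
Reactants: 14 methyl (2R)-3-Ar-2-hydroxypropanoate
Product: 15 methyl (2R)-3-Ar-2-(TBSO)propanoate
Conditions: TBSCl, imidazole, DMF, rt
Reagents that add atoms: tert-butyldimethylsilyl chloride, CC(C)(C)[Si](C)(C)Cl
Why: Silylation of the secondary alcohol. The silyl ether marks the C3 oxygen of flavan A as the one to be freed and acylated later.

Step 7
Reactants: 14 methyl (2R)-3-Ar-2-hydroxypropanoate
Product: 16 methyl (2R)-2-(benzyloxy)-3-Ar-propanoate
Conditions: BnBr, Ag2O, CH2Cl2, rt, dark
Reagents that add atoms: benzyl bromide, BrCc1ccccc1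
Why: O-benzylation under non-basic silver oxide conditions, which avoid enolisation of the α-hydroxy ester. The benzyl ether keeps the C3 oxygen of flavan B masked until the last step.

Step 8
Reactants: 16 methyl (2R)-2-(benzyloxy)-3-Ar-propanoate
Product: 17 (2R)-2-(benzyloxy)-3-Ar-propanoic acid
Conditions: LiOH, THF/H2O, 0 °C; dilute HCl work-up
Reagents that add atoms: lithium hydroxide, [Li+].[OH-]
Why: Saponification; the α-alkoxy ester is attacked at the carbonyl faster than it enolises at 0 °C.

Step 9
Reactants: 17 (2R)-2-(benzyloxy)-3-Ar-propanoic acid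
Product: 18 S-phenyl (2R)-2-(benzyloxy)-3-Ar-propanethioate
Conditions: PhSH, DCC, DMAP (cat.), CH2Cl2, 0 °C to rt
Reagents that add atoms: thiophenol, Sc1ccccc1
Why: Steglich-type thioesterification; gives the acyl donor for step 16.

Step 10
Reactants: 8 4-bromo-6,7-bis(benzyloxy)indan-1-one; 15 methyl (2R)-3-Ar-2-(TBSO)propanoate
Product: 20 4-bromo-6,7-bis(benzyloxy)-2-[(2R)-3-Ar-2-(TBSO)propanoyl]indan-1-one (ring enol), via lithium enolate 19 (not isolated)
Conditions: 8 (2 equiv), LiN(iPr)2, THF, −78 °C; then 15, −78 to 0 °C; AcOH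
Reagents that add atoms: none
Why: Crossed Claisen acylation: the enolate of 8 attacks the ester, which its α-oxygen activates. A second equivalent of enolate deprotonates the diketone, which drives the reaction and keeps free amide base away from the α-silyloxy centre; the product rests as the chelated enol.

Step 11
Reactants: 20 4-bromo-6,7-bis(benzyloxy)-2-[(2R)-3-Ar-2-(TBSO)propanoyl]indan-1-one (ring enol); 21 vinyl acetate
Product: 23 6-acetoxy-1-bromo-3,4-bis(benzyloxy)-8-[(2R)-3-Ar-2-(TBSO)propanoyl]-6,7,8,9-tetrahydro-5H-benzo[7]annulen-5-one (C6/C8 epimers), via cyclobutanol photoadduct 22 (not isolated)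
Conditions: hν (350–370 nm, Pyrex), 21 (excess), degassed MeCN, 0–10 °C, partial conversion with recycling of 20
Reagents that add atoms: none
Why: The chelated ring enol of 20 is a β-hydroxy enone; its excited state should bond through C2 of the indanone to the CH2 end of 21, giving a 1,4-biradical with a benzylic α-hydroxy radical on C1 and an α-acetoxy radical, which collapses to cyclobutanol 22. 22 is a strained aldol and should fragment at once by retro-aldol cleavage of the old C1–C2 bond, giving the 1,5-diketone 23. The closest known reaction type is the de Mayo reaction of enolised 1,3-diketones, as used for two-carbon enlargement of cyclic 2-acyl ketones. The four-membered ring closes by biradical collapse, a [2+2] annulation across C1–C2 that gives a bicyclo[3.2.0] core. The seven-membered ring is not closed by a cyclisation; it appears when the bond shared by the four- and five-membered rings breaks. C6 and C8 form without control (C8 by protonation of the released enol) and both are removed on aromatisation, while the silyloxy centre is a spectator. Reaction through the ring enol is needed: its endocyclic double bond cannot relax by twisting, its biradical is benzylic, and the peri benzyloxy oxygen is a second hydrogen-bond acceptor that holds the proton on the ring oxygen. Head-to-tail orientation follows from first bonding at the unsubstituted alkene carbon, and the long wavelength, absorbed only by the enol chromophore, keeps the aryl bromide intact.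

Step 12
Reactants: 23 6-acetoxy-1-bromo-3,4-bis(benzyloxy)-8-[(2R)-3-Ar-2-(TBSO)propanoyl]-6,7,8,9-tetrahydro-5H-benzo[7]annulen-5-one
Product: 24 1-bromo-3,4-bis(benzyloxy)-6-hydroxy-8-[(2R)-3-Ar-2-(TBSO)propanoyl]-6,7,8,9-tetrahydro-5H-benzo[7]annulen-5-one
Conditions: K2CO3 (cat.), MeOH, 0 °C, Ar
Reagents that add atoms: none
Why: Base-catalysed methanolysis of the α-acetoxy ketone, an activated ester, at low temperature. C6 and C8 need not be preserved, and the hindered α-silyloxy C–H should not be touched under these conditions.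

Step 13
Reactants: 24 1-bromo-3,4-bis(benzyloxy)-6-hydroxy-8-[(2R)-3-Ar-2-(TBSO)propanoyl]-6,7,8,9-tetrahydro-5H-benzo[7]annulen-5-one
Product: 26 1-bromo-3,4-bis(benzyloxy)-6-hydroxy-8-[(2R)-3-Ar-2-(TBSO)propanoyl]-5H-benzo[7]annulen-5-one, via 5,6-dione 25 (not isolated)
Conditions: Dess–Martin periodinane, CH2Cl2, 0 °C to rt; then DDQ (1 equiv), rt
Reagents that add atoms: none
Why: Dess–Martin oxidation turns the acyloin into the 1,2-dione, which enolises toward C7. The quinone then abstracts hydride from C9, which is benzylic and allylic to the enol of the exocyclic ketone, and loss of a proton gives the tropolone; the gain in aromaticity should make this site react first.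

Step 14
Reactants: 26 1-bromo-3,4-bis(benzyloxy)-6-hydroxy-8-[(2R)-3-Ar-2-(TBSO)propanoyl]-5H-benzo[7]annulen-5-one
Product: 27 1-bromo-3,4,6-tris(benzyloxy)-8-[(2R)-3-Ar-2-(TBSO)propanoyl]-5H-benzo[7]annulen-5-one
Conditions: BnBr, K2CO3, acetone, rt
Reagents that add atoms: benzyl bromide, BrCc1ccccc1
Why: O-alkylation of the acidic tropolone under mild carbonate conditions. The ether keeps the chelating hydroxy ketone away from palladium, copper and boron in steps 15 and 16 and is removed in step 20.

Step 15
Reactants: 27 1-bromo-3,4,6-tris(benzyloxy)-8-[(2R)-3-Ar-2-(TBSO)propanoyl]-5H-benzo[7]annulen-5-one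
Product: 29 {3,4,6-tris(benzyloxy)-5-oxo-8-[(2R)-3-Ar-2-(TBSO)propanoyl]-5H-benzo[7]annulen-1-yl}boronic acid, via pinacol boronate 28 (not isolated)
Conditions: B2pin2, PdCl2(dppf) (cat.), KOAc, 1,4-dioxane, 85 °C; then NaIO4, NH4OAc, acetone/H2O, rt
Reagents that add atoms: bis(pinacolato)diboron, CC1(C)OB(OC1(C)C)B1OC(C)(C)C(C)(C)O1; water, O
Why: Miyaura borylation of the aryl bromide, then periodate cleavage of the pinacol ester in buffered medium. The free boronic acid is the form that transmetalates well in step 16.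

Step 16
Reactants: 29 {3,4,6-tris(benzyloxy)-5-oxo-8-[(2R)-3-Ar-2-(TBSO)propanoyl]-5H-benzo[7]annulen-1-yl}boronic acid; 18 S-phenyl (2R)-2-(benzyloxy)-3-Ar-propanethioate
Product: 30 3,4,6-tris(benzyloxy)-1-[(2R)-2-(benzyloxy)-3-Ar-propanoyl]-8-[(2R)-3-Ar-2-(TBSO)propanoyl]-5H-benzo[7]annulen-5-one
Conditions: Pd2(dba)3 (cat.), tri(2-furyl)phosphine, CuO2C(C4H3S) (copper thiophene-2-carboxylate), THF, 50 °C
Reagents that add atoms: none
Why: Liebeskind–Srogl coupling: zerovalent palladium inserts into the C–S bond, and the copper carboxylate binds sulfur and activates boron. The ketone forms without base, so neither α-oxygenated stereocentre can enolise.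

Step 17
Reactants: 30 3,4,6-tris(benzyloxy)-1-[(2R)-2-(benzyloxy)-3-Ar-propanoyl]-8-[(2R)-3-Ar-2-(TBSO)propanoyl]-5H-benzo[7]annulen-5-one
Product: 32 3,4,6-tris(benzyloxy)-1-[(2R,3R)-3,5,7-tris(benzyloxy)chroman-2-yl]-8-[(2R,3R)-5,7-bis(benzyloxy)-3-(TBSO)chroman-2-yl]-5H-benzo[7]annulen-5-one, via bis-phenol diketone 31 (not isolated)
Conditions: Et3SiH (excess), CF3CO2H, CH2Cl2, −20 to 0 °C
Reagents that add atoms: none
Why: Acid removes both MOM groups (the silane reduces the methoxymethyl cation before it can alkylate the electron-rich rings) and each phenol closes on its ketone by 6-exo-trig addition. Ionic reduction of the two cyclic oxocarbenium ions completes the double reductive etherification. In each half-chair cation the C3 oxygen should lie pseudo-axial to avoid allylic strain with the C2 substituent, and hydride should enter axially on the opposite face, placing the C2 substituent and the C3 oxygen cis and making both new centres (2R) from the (3R) centres already present.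

Step 18
Reactants: 32 3,4,6-tris(benzyloxy)-1-[(2R,3R)-3,5,7-tris(benzyloxy)chroman-2-yl]-8-[(2R,3R)-5,7-bis(benzyloxy)-3-(TBSO)chroman-2-yl]-5H-benzo[7]annulen-5-one
Product: 33 3,4,6-tris(benzyloxy)-1-[(2R,3R)-3,5,7-tris(benzyloxy)chroman-2-yl]-8-[(2R,3R)-5,7-bis(benzyloxy)-3-hydroxychroman-2-yl]-5H-benzo[7]annulen-5-one
Conditions: HF·pyridine, THF/pyridine, 0 °C to rt
Reagents that add atoms: none
Why: Fluoride cleaves only the silyl ether. This frees the C3 hydroxyl of flavan A while that of flavan B stays benzylated, which tells the two flavans apart.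

Step 19
Reactants: 33 3,4,6-tris(benzyloxy)-1-[(2R,3R)-3,5,7-tris(benzyloxy)chroman-2-yl]-8-[(2R,3R)-5,7-bis(benzyloxy)-3-hydroxychroman-2-yl]-5H-benzo[7]annulen-5-one; 34 3,4,5-tris(benzyloxy)benzoic acid
Product: 35 (2R,3R)-5,7-bis(benzyloxy)-2-{3,4,6-tris(benzyloxy)-5-oxo-1-[(2R,3R)-3,5,7-tris(benzyloxy)chroman-2-yl]-5H-benzo[7]annulen-8-yl}chroman-3-yl 3,4,5-tris(benzyloxy)benzoate
Conditions: DCC, DMAP, CH2Cl2, rt
Reagents that add atoms: none
Why: Steglich esterification of the only free hydroxyl; acylation of the axial C3 alcohol of cis-flavans by this protected acid is a standard transformation.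

Step 20
Reactants: 35 (2R,3R)-5,7-bis(benzyloxy)-2-{3,4,6-tris(benzyloxy)-5-oxo-1-[(2R,3R)-3,5,7-tris(benzyloxy)chroman-2-yl]-5H-benzo[7]annulen-8-yl}chroman-3-yl 3,4,5-tris(benzyloxy)benzoate
Product: 36 (2R,3R)-5,7-dihydroxy-2-{3,4,5-trihydroxy-6-oxo-1-[(2R,3R)-3,5,7-trihydroxychroman-2-yl]-6H-benzo[7]annulen-8-yl}chroman-3-yl 3,4,5-trihydroxybenzoate
Conditions: H2 (1 atm), Pd(OH)2/C, THF/MeOH, rt
Reagents that add atoms: none
Why: Hydrogenolysis of all eleven benzyl ethers (aryl, alkyl and tropolone) under neutral conditions. The ester, the four stereocentres and the C2–O bonds of the 3-oxygenated flavans should stay in place.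

## Compound list

1 | 3,4-bis(benzyloxy)benzaldehyde | O=Cc1ccc(OCc2ccccc2)c(OCc2ccccc2)c1 | starting material
2 | 2-bromo-4,5-bis(benzyloxy)benzaldehyde | O=Cc1cc(OCc2ccccc2)c(OCc2ccccc2)cc1Br | intermediate
3 | Meldrum's acid (2,2-dimethyl-1,3-dioxane-4,6-dione) | CC1(C)OC(=O)CC(=O)O1 | starting material
4 | 5-[2-bromo-4,5-bis(benzyloxy)benzylidene] Meldrum's acid | CC1(C)OC(=O)C(=Cc2cc(OCc3ccccc3)c(OCc3ccccc3)cc2Br)C(=O)O1 | intermediate (not isolated)
5 | 5-[2-bromo-4,5-bis(benzyloxy)benzyl] Meldrum's acid | CC1(C)OC(=O)C(Cc2cc(OCc3ccccc3)c(OCc3ccccc3)cc2Br)C(=O)O1 | intermediate (not isolated)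
6 | 3-[2-bromo-4,5-bis(benzyloxy)phenyl]propanoic acid | OC(=O)CCc1cc(OCc2ccccc2)c(OCc2ccccc2)cc1Br | intermediate
7 | 3-[2-bromo-4,5-bis(benzyloxy)phenyl]propanoyl chloride | ClC(=O)CCc1cc(OCc2ccccc2)c(OCc2ccccc2)cc1Br | intermediate (not isolated)
8 | 4-bromo-6,7-bis(benzyloxy)indan-1-one | O=C1CCc2c(Br)cc(OCc3ccccc3)c(OCc3ccccc3)c12 | intermediate
9 | 3,5-bis(benzyloxy)phenol | Oc1cc(OCc2ccccc2)cc(OCc2ccccc2)c1 | starting material
10 | 1,3-bis(benzyloxy)-5-(methoxymethoxy)benzene | COCOc1cc(OCc2ccccc2)cc(OCc2ccccc2)c1 | intermediate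
11 | methyl (R)-glycidate (methyl (2R)-oxirane-2-carboxylate) | COC(=O)[C@H]1CO1 | starting material
12 | 2,4-bis(benzyloxy)-6-(methoxymethoxy)phenyllithium | [Li]c1c(OCOC)cc(OCc2ccccc2)cc1OCc1ccccc1 | intermediate (not isolated)
13 | 2,4-bis(benzyloxy)-6-(methoxymethoxy)phenylmagnesium bromide | Br[Mg]c1c(OCOC)cc(OCc2ccccc2)cc1OCc1ccccc1 | intermediate (not isolated)
14 | methyl (2R)-3-Ar-2-hydroxypropanoate | COC(=O)[C@H](O)Cc1c(OCOC)cc(OCc2ccccc2)cc1OCc1ccccc1 | intermediate
15 | methyl (2R)-3-Ar-2-(TBSO)propanoate | COC(=O)[C@H](O[Si](C)(C)C(C)(C)C)Cc1c(OCOC)cc(OCc2ccccc2)cc1OCc1ccccc1 | intermediate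
16 | methyl (2R)-2-(benzyloxy)-3-Ar-propanoate | COC(=O)[C@H](OCc1ccccc1)Cc1c(OCOC)cc(OCc2ccccc2)cc1OCc1ccccc1 | intermediate
17 | (2R)-2-(benzyloxy)-3-Ar-propanoic acid | OC(=O)[C@H](OCc1ccccc1)Cc1c(OCOC)cc(OCc2ccccc2)cc1OCc1ccccc1 | intermediate
18 | S-phenyl (2R)-2-(benzyloxy)-3-Ar-propanethioate | O=C(Sc1ccccc1)[C@H](OCc1ccccc1)Cc1c(OCOC)cc(OCc2ccccc2)cc1OCc1ccccc1 | intermediate
19 | lithium enolate of 8 | [Li]OC1=CCc2c(Br)cc(OCc3ccccc3)c(OCc3ccccc3)c12 | intermediate (not isolated)
20 | 4-bromo-6,7-bis(benzyloxy)-2-[(2R)-3-Ar-2-(TBSO)propanoyl]indan-1-one, ring enol | OC1=C(C(=O)[C@H](O[Si](C)(C)C(C)(C)C)Cc2c(OCOC)cc(OCc3ccccc3)cc2OCc2ccccc2)Cc2c(Br)cc(OCc3ccccc3)c(OCc3ccccc3)c12 | intermediate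
21 | vinyl acetate | C=COC(C)=O | starting material
22 | cyclobutanol photoadduct (acetoxy carbon bonded to the carbinol carbon; ring centres unassigned) | OC12C(OC(C)=O)CC1(C(=O)[C@H](O[Si](C)(C)C(C)(C)C)Cc1c(OCOC)cc(OCc3ccccc3)cc1OCc1ccccc1)Cc1c(Br)cc(OCc3ccccc3)c(OCc3ccccc3)c12 | intermediate (not isolated)
23 | 6-acetoxy-1-bromo-3,4-bis(benzyloxy)-8-[(2R)-3-Ar-2-(TBSO)propanoyl]-6,7,8,9-tetrahydro-5H-benzo[7]annulen-5-one (C6/C8 epimers) | O=C(C1Cc2c(Br)cc(OCc3ccccc3)c(OCc3ccccc3)c2C(=O)C(OC(C)=O)C1)[C@H](O[Si](C)(C)C(C)(C)C)Cc1c(OCOC)cc(OCc2ccccc2)cc1OCc1ccccc1 | intermediate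
24 | 1-bromo-3,4-bis(benzyloxy)-6-hydroxy-8-[(2R)-3-Ar-2-(TBSO)propanoyl]-6,7,8,9-tetrahydro-5H-benzo[7]annulen-5-one | O=C(C1Cc2c(Br)cc(OCc3ccccc3)c(OCc3ccccc3)c2C(=O)C(O)C1)[C@H](O[Si](C)(C)C(C)(C)C)Cc1c(OCOC)cc(OCc2ccccc2)cc1OCc1ccccc1 | intermediate
25 | 1-bromo-3,4-bis(benzyloxy)-8-[(2R)-3-Ar-2-(TBSO)propanoyl]-8,9-dihydro-5H-benzo[7]annulene-5,6(7H)-dione | O=C(C1Cc2c(Br)cc(OCc3ccccc3)c(OCc3ccccc3)c2C(=O)C(=O)C1)[C@H](O[Si](C)(C)C(C)(C)C)Cc1c(OCOC)cc(OCc2ccccc2)cc1OCc1ccccc1 | intermediate (not isolated)
26 | 1-bromo-3,4-bis(benzyloxy)-6-hydroxy-8-[(2R)-3-Ar-2-(TBSO)propanoyl]-5H-benzo[7]annulen-5-one | O=C(C1=Cc2c(Br)cc(OCc3ccccc3)c(OCc3ccccc3)c2C(=O)C(O)=C1)[C@H](O[Si](C)(C)C(C)(C)C)Cc1c(OCOC)cc(OCc2ccccc2)cc1OCc1ccccc1 | intermediate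
27 | 1-bromo-3,4,6-tris(benzyloxy)-8-[(2R)-3-Ar-2-(TBSO)propanoyl]-5H-benzo[7]annulen-5-one | O=C(C1=Cc2c(Br)cc(OCc3ccccc3)c(OCc3ccccc3)c2C(=O)C(OCc2ccccc2)=C1)[C@H](O[Si](C)(C)C(C)(C)C)Cc1c(OCOC)cc(OCc2ccccc2)cc1OCc1ccccc1 | intermediate
28 | pinacol boronate of 29 | O=C(C1=Cc2c(B3OC(C)(C)C(C)(C)O3)cc(OCc3ccccc3)c(OCc3ccccc3)c2C(=O)C(OCc2ccccc2)=C1)[C@H](O[Si](C)(C)C(C)(C)C)Cc1c(OCOC)cc(OCc2ccccc2)cc1OCc1ccccc1 | intermediate (not isolated)
29 | {3,4,6-tris(benzyloxy)-5-oxo-8-[(2R)-3-Ar-2-(TBSO)propanoyl]-5H-benzo[7]annulen-1-yl}boronic acid | O=C(C1=Cc2c(B(O)O)cc(OCc3ccccc3)c(OCc3ccccc3)c2C(=O)C(OCc2ccccc2)=C1)[C@H](O[Si](C)(C)C(C)(C)C)Cc1c(OCOC)cc(OCc2ccccc2)cc1OCc1ccccc1 | intermediate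
30 | 3,4,6-tris(benzyloxy)-1-[(2R)-2-(benzyloxy)-3-Ar-propanoyl]-8-[(2R)-3-Ar-2-(TBSO)propanoyl]-5H-benzo[7]annulen-5-one | O=C(C1=Cc2c(C(=O)[C@H](OCc3ccccc3)Cc3c(OCOC)cc(OCc4ccccc4)cc3OCc3ccccc3)cc(OCc3ccccc3)c(OCc3ccccc3)c2C(=O)C(OCc2ccccc2)=C1)[C@H](O[Si](C)(C)C(C)(C)C)Cc1c(OCOC)cc(OCc2ccccc2)cc1OCc1ccccc1 | intermediate
31 | diketone 30 with both MOM groups replaced by free phenols | O=C(C1=Cc2c(C(=O)[C@H](OCc3ccccc3)Cc3c(O)cc(OCc4ccccc4)cc3OCc3ccccc3)cc(OCc3ccccc3)c(OCc3ccccc3)c2C(=O)C(OCc2ccccc2)=C1)[C@H](O[Si](C)(C)C(C)(C)C)Cc1c(O)cc(OCc2ccccc2)cc1OCc1ccccc1 | intermediate (not isolated)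
32 | 3,4,6-tris(benzyloxy)-1-[(2R,3R)-3,5,7-tris(benzyloxy)chroman-2-yl]-8-[(2R,3R)-5,7-bis(benzyloxy)-3-(TBSO)chroman-2-yl]-5H-benzo[7]annulen-5-one | CC(C)(C)[Si](C)(C)O[C@@H]1Cc2c(OCc3ccccc3)cc(OCc3ccccc3)cc2O[C@@H]1C1=Cc2c([C@H]3Oc4cc(OCc5ccccc5)cc(OCc5ccccc5)c4C[C@H]3OCc3ccccc3)cc(OCc3ccccc3)c(OCc3ccccc3)c2C(=O)C(OCc2ccccc2)=C1 | intermediate
33 | 3,4,6-tris(benzyloxy)-1-[(2R,3R)-3,5,7-tris(benzyloxy)chroman-2-yl]-8-[(2R,3R)-5,7-bis(benzyloxy)-3-hydroxychroman-2-yl]-5H-benzo[7]annulen-5-one | O[C@@H]1Cc2c(OCc3ccccc3)cc(OCc3ccccc3)cc2O[C@@H]1C1=Cc2c([C@H]3Oc4cc(OCc5ccccc5)cc(OCc5ccccc5)c4C[C@H]3OCc3ccccc3)cc(OCc3ccccc3)c(OCc3ccccc3)c2C(=O)C(OCc2ccccc2)=C1 | intermediate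
34 | 3,4,5-tris(benzyloxy)benzoic acid | OC(=O)c1cc(OCc2ccccc2)c(OCc2ccccc2)c(OCc2ccccc2)c1 | starting material
35 | (2R,3R)-5,7-bis(benzyloxy)-2-{3,4,6-tris(benzyloxy)-5-oxo-1-[(2R,3R)-3,5,7-tris(benzyloxy)chroman-2-yl]-5H-benzo[7]annulen-8-yl}chroman-3-yl 3,4,5-tris(benzyloxy)benzoate | O=C(O[C@@H]1Cc2c(OCc3ccccc3)cc(OCc3ccccc3)cc2O[C@@H]1C1=Cc2c([C@H]3Oc4cc(OCc5ccccc5)cc(OCc5ccccc5)c4C[C@H]3OCc3ccccc3)cc(OCc3ccccc3)c(OCc3ccccc3)c2C(=O)C(OCc2ccccc2)=C1)c1cc(OCc2ccccc2)c(OCc2ccccc2)c(OCc2ccccc2)c1 | intermediate
36 | (2R,3R)-5,7-dihydroxy-2-{3,4,5-trihydroxy-6-oxo-1-[(2R,3R)-3,5,7-trihydroxychroman-2-yl]-6H-benzo[7]annulen-8-yl}chroman-3-yl 3,4,5-trihydroxybenzoate | O=C(O[C@@H]1Cc2c(O)cc(O)cc2O[C@@H]1c1cc(=O)c(O)c2c(O)c(O)cc([C@H]3Oc4cc(O)cc(O)c4C[C@H]3O)c2c1)c1cc(O)c(O)c(O)c1 | target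

## Step count and least certain steps

Total: 20 steps. Longest linear sequence: 14 steps (1 → 2 → 6 → 8 → 20 → 23 → 24 → 26 → 27 → 29 → 30 → 32 → 33 → 35 → 36; the sequence from 9 through 15 is equally long).

**Step 11 (key step).** The most likely failures are addition in the wrong orientation or through the exocyclic enol tautomer, and secondary photolysis of the aryl ketone product during long irradiation. The reasons are that the alkene is only moderately polarised, both enol tautomers are accessible in the excited state, and chelated aryl enols lose excitation quickly by proton transfer. The fallback keeps the same chromophore but removes the orientation variable and shortens the later oxidation work. It sets out from 20 and uses vinylene carbonate, a symmetric alkene, in the photocycloaddition. The ring-expanded 6,7-cyclic carbonate F3 is treated with DBU: deprotonation at C8 expels the C7 oxygen, the carbonate loses carbon dioxide, and 8-acyl-1-bromo-3,4-bis(benzyloxy)-6-hydroxy-6,9-dihydro-5H-benzo[7]annulen-5-one F4 results. Dess–Martin oxidation of F4 gives a dione that enolises to the tropolone, so the fallback returns at 26 and bypasses steps 12 and 13.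

**Step 10.** The most likely failure is proton transfer in place of acylation, because the ester is hindered by the silyloxy and arylmethyl groups, together with slow enolisation of the ester and erosion of its configuration. The fallback is an aldol addition followed by oxidation. It sets out from 15, which i-Bu2AlH at −78 °C reduces to (2R)-3-Ar-2-(TBSO)propanal F1. Enolate 19 adds to F1 to give the β-hydroxy ketone 4-bromo-6,7-bis(benzyloxy)-2-[(2R)-1-hydroxy-3-Ar-2-(TBSO)propyl]indan-1-one F2 as an epimer mixture. Dess–Martin oxidation of F2 returns to the route at 20.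

**Step 13.** The most likely failure is hydride abstraction at the wrong site: the 2,4,6-trioxygenated benzylic CH2 of the chain is itself a good hydride donor toward the quinone, so the chain may be oxidised alongside the ring. The fallback replaces hydride abstraction by a Saegusa–Ito oxidation. It sets out from 25, isolated after the Dess–Martin stage. Me3SiOTf and Et3N convert 25 into the bis(trimethylsilyl) dienol ether F5 (silyl ethers on O6 and on the enol of the exocyclic ketone toward C8). Pd(OAc)2 in MeCN then introduces the C8–C9 double bond by β-hydride elimination from the palladium enolate. Aqueous work-up removes the remaining silyl group and returns to the route at 26.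

**Step 16.** The most likely failure is slow transmetalation of the hindered, electron-rich boronic acid (peri to C9–H), leading to protodeboronation before coupling. The fallback forms the same bond by 1,2-addition and oxidation. It sets out from 29 and 16: 16 is reduced with i-Bu2AlH at −78 °C to (2R)-2-(benzyloxy)-3-Ar-propanal F6. Rhodium-catalysed addition of 29 to F6 (Rh(acac)(CO)2, dppf, aqueous DME) gives the secondary alcohol F7, the carbinol analogue of 30, as an epimer mixture. Dess–Martin oxidation of F7 returns to the route at 30.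

**Step 17.** Several things can go wrong:
- incomplete ionisation at the ketone on the electron-poor tropone ring;
- loss of a proton from that cation to an enol ether, with loss of C3 configuration;
- poor facial selectivity at one of the two centres;
- cleavage of the silyl or tropolone benzyl ether by the acid;
- over-reduction of the C2–O bond of flavan B.

Two different ketones react in one pot, so conditions cannot be tuned for each. The fallback closes the rings one at a time. It sets out from 27, whose single ketone is closed under the same acid and silane to the flavan A bromide F8. Borylation and periodate cleavage as in step 15 give boronic acid F9, coupling with 18 as in step 16 gives ketone F10, and a second reductive etherification closes flavan B and returns to the route at 32.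

**Step 20.** The most likely failure is saturation of the tropolone ring, or hydrogenolysis of a benzylic C2–O bond, before all eleven benzyl ethers are gone. The fallback is Lewis-acid debenzylation: 35 is treated with BCl3 and pentamethylbenzene as benzyl-cation scavenger in CH2Cl2 at −78 °C and goes directly to 36 without a new intermediate.

## Further compounds

F1 | step 10 | (2R)-3-Ar-2-(TBSO)propanal | O=C[C@H](O[Si](C)(C)C(C)(C)C)Cc1c(OCOC)cc(OCc2ccccc2)cc1OCc1ccccc1
F2 | step 10 | 4-bromo-6,7-bis(benzyloxy)-2-[(2R)-1-hydroxy-3-Ar-2-(TBSO)propyl]indan-1-one (epimers at the two new centres) | O=C1C(C(O)[C@H](O[Si](C)(C)C(C)(C)C)Cc2c(OCOC)cc(OCc3ccccc3)cc2OCc2ccccc2)Cc2c(Br)cc(OCc3ccccc3)c(OCc3ccccc3)c12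
F3 | step 11 | 6,7-cyclic carbonate of 1-bromo-3,4-bis(benzyloxy)-6,7-dihydroxy-8-[(2R)-3-Ar-2-(TBSO)propanoyl]-6,7,8,9-tetrahydro-5H-benzo[7]annulen-5-one | O=C(C1Cc2c(Br)cc(OCc3ccccc3)c(OCc3ccccc3)c2C(=O)C2OC(=O)OC12)[C@H](O[Si](C)(C)C(C)(C)C)Cc1c(OCOC)cc(OCc2ccccc2)cc1OCc1ccccc1
F4 | step 11 | 1-bromo-3,4-bis(benzyloxy)-6-hydroxy-8-[(2R)-3-Ar-2-(TBSO)propanoyl]-6,9-dihydro-5H-benzo[7]annulen-5-one | O=C(C1=CC(O)C(=O)c2c(OCc3ccccc3)c(OCc3ccccc3)cc(Br)c2C1)[C@H](O[Si](C)(C)C(C)(C)C)Cc1c(OCOC)cc(OCc2ccccc2)cc1OCc1ccccc1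
F5 | step 13 | bis(trimethylsilyl) dienol ether of 25 (silyl on O6 and on the exocyclic enol toward C8) | C[Si](C)(C)OC(=C1Cc2c(Br)cc(OCc3ccccc3)c(OCc3ccccc3)c2C(=O)C(O[Si](C)(C)C)=C1)[C@H](O[Si](C)(C)C(C)(C)C)Cc1c(OCOC)cc(OCc2ccccc2)cc1OCc1ccccc1
F6 | step 16 | (2R)-2-(benzyloxy)-3-Ar-propanal | O=C[C@H](OCc1ccccc1)Cc1c(OCOC)cc(OCc2ccccc2)cc1OCc1ccccc1
F7 | step 16 | 3,4,6-tris(benzyloxy)-1-[(2R)-2-(benzyloxy)-1-hydroxy-3-Ar-propyl]-8-[(2R)-3-Ar-2-(TBSO)propanoyl]-5H-benzo[7]annulen-5-one (carbinol epimers) | O=C(C1=Cc2c(C(O)[C@H](OCc3ccccc3)Cc3c(OCOC)cc(OCc4ccccc4)cc3OCc3ccccc3)cc(OCc3ccccc3)c(OCc3ccccc3)c2C(=O)C(OCc2ccccc2)=C1)[C@H](O[Si](C)(C)C(C)(C)C)Cc1c(OCOC)cc(OCc2ccccc2)cc1OCc1ccccc1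
F8 | step 17 | 1-bromo-3,4,6-tris(benzyloxy)-8-[(2R,3R)-5,7-bis(benzyloxy)-3-(TBSO)chroman-2-yl]-5H-benzo[7]annulen-5-one | CC(C)(C)[Si](C)(C)O[C@@H]1Cc2c(OCc3ccccc3)cc(OCc3ccccc3)cc2O[C@@H]1C1=Cc2c(Br)cc(OCc3ccccc3)c(OCc3ccccc3)c2C(=O)C(OCc2ccccc2)=C1
F9 | step 17 | {3,4,6-tris(benzyloxy)-8-[(2R,3R)-5,7-bis(benzyloxy)-3-(TBSO)chroman-2-yl]-5-oxo-5H-benzo[7]annulen-1-yl}boronic acid | CC(C)(C)[Si](C)(C)O[C@@H]1Cc2c(OCc3ccccc3)cc(OCc3ccccc3)cc2O[C@@H]1C1=Cc2c(B(O)O)cc(OCc3ccccc3)c(OCc3ccccc3)c2C(=O)C(OCc2ccccc2)=C1
F10 | step 17 | 3,4,6-tris(benzyloxy)-1-[(2R)-2-(benzyloxy)-3-Ar-propanoyl]-8-[(2R,3R)-5,7-bis(benzyloxy)-3-(TBSO)chroman-2-yl]-5H-benzo[7]annulen-5-one | CC(C)(C)[Si](C)(C)O[C@@H]1Cc2c(OCc3ccccc3)cc(OCc3ccccc3)cc2O[C@@H]1C1=Cc2c(C(=O)[C@H](OCc3ccccc3)Cc3c(OCOC)cc(OCc4ccccc4)cc3OCc3ccccc3)cc(OCc3ccccc3)c(OCc3ccccc3)c2C(=O)C(OCc2ccccc2)=C1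
F0 | step 20 | none | none
A1 | alternative 1 | (E)-2'-hydroxychalcone: 1-[2-hydroxy-4,6-bis(benzyloxy)phenyl]-3-(benzylated benzotropolon-8-yl carrying benzylated flavan B on C1)prop-2-en-1-one | Oc1cc(OCc2ccccc2)cc(OCc2ccccc2)c1C(=O)/C=C/c1cc(=O)c(OCc2ccccc2)c2c(OCc3ccccc3)c(OCc3ccccc3)cc([C@H]3Oc4cc(OCc5ccccc5)cc(OCc5ccccc5)c4C[C@H]3OCc3ccccc3)c2c1
A2 | alternative 1 | 5,7-bis(benzyloxy)flavanone of flavan A (4-keto level, C2 configured as in the target) | O=C1C[C@@H](c3cc(=O)c(OCc9ccccc9)c4c(OCc9ccccc9)c(OCc9ccccc9)cc([C@H]5Oc6cc(OCc9ccccc9)cc(OCc9ccccc9)c6C[C@H]5OCc9ccccc9)c4c3)Oc2cc(OCc9ccccc9)cc(OCc9ccccc9)c12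
A3 | alternative 2 | 8-(hydroxyacetyl) benzotropolone, benzylated and carrying benzylated flavan B on C1 | OCC(=O)c1cc(=O)c(OCc2ccccc2)c2c(OCc3ccccc3)c(OCc3ccccc3)cc([C@H]3Oc4cc(OCc5ccccc5)cc(OCc5ccccc5)c4C[C@H]3OCc3ccccc3)c2c1
A4 | alternative 2 | 2-[(phenylsulfonyl)methyl]-3,5-bis(benzyloxy)phenol | Oc1cc(OCc2ccccc2)cc(OCc2ccccc2)c1CS(=O)(=O)c1ccccc1
A5 | alternative 2 | 2-hydroxyflavan-3-ol hemiketal of flavan A (C3 as in the target, C2 anomers unassigned) | O[C@@H]1Cc2c(OCc9ccccc9)cc(OCc9ccccc9)cc2OC1(O)c1cc(=O)c(OCc9ccccc9)c2c(OCc9ccccc9)c(OCc9ccccc9)cc([C@H]3Oc4cc(OCc9ccccc9)cc(OCc9ccccc9)c4C[C@H]3OCc9ccccc9)c2c1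
A6 | alternative 3 | methyl 8-bromo-5,6-bis(benzyloxy)-4-(trimethylsilyloxy)-1,2-dihydronaphthalene-2-carboxylate (racemic) | COC(=O)C1Cc2c(Br)cc(OCc3ccccc3)c(OCc3ccccc3)c2C(O[Si](C)(C)C)=C1
A7 | alternative 3 | methyl 1,6-dibromo-3,4-bis(benzyloxy)-5-oxo-8,9-dihydro-5H-benzo[7]annulene-8-carboxylate (racemic) | COC(=O)C1Cc2c(Br)cc(OCc9ccccc9)c(OCc9ccccc9)c2C(=O)C(Br)=C1
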